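I began at late times: in the amber run the target was still rising after 16 min, but more slowly than in the stretch before.

| setting | amber | ochre | green | violet |
|---|---|---|---|---|
| substrate | 120 mM | 72.0 mM | 360 mM | 120 mM |
| coupling partner | 180 mM | 132 mM | 180 mM | 180 mM |
| target |  |  |  | 60.0 mM |
| time |  |  |  | 23 min |

- amber run (time / min: [target] / mM): 1.8: 3.8; 5.3: 13.3; 10: 27.4; 16: 37.6; 23: 42.2
- ochre run (time / min: [target] / mM): 1.8: 1.0; 5.3: 7.7; 10: 13.4; 16: 20.3; 23: 22.5
- green run (time / min: [target] / mM): 1.8: 7.5; 5.3: 40.1; 10: 74.2; 16: 97.3; 23: 109.7

(scatter of a reading: 0.6 mM)

1. order of the initial rate in [substrate], near the charge of the amber run, the rate being that where two percent of its substrate are target (one fixed amount of target, the same in the runs compared)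
2. order of the initial rate in [coupling partner], near the charge of the amber run, the rate being that where two percent of its substrate are target
3. target in the violet run at 23 min, as a share of the substrate charged

- Overall: substrate + coupling partner -> target.
- Constant volume, constant temperature.
- Bound and free are read together.
- "The second partner" is coupling partner.
- An order is taken over about fifteen percent of the charge, up and down.
- A share of target counts the target that was charged too.

I compared two late stretches of the amber run. Its net rate was 1.70 mM/min from 10 min to 16 min, then 0.657 mM/min from 16 min to 23 min. Dividing that fall by the rise in mean target between the stretches measures the slowing against target made, not against the clock. I named the result the late slowing constant, λ, the drop in net rate per mM of target gained: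

λ = (earlier rate − later rate) / (rise in mean target) = 0.141 /min

The violet flask is the amber charge plus 60.0 mM of target, so I built it up one process at a time.

With the main step alone, substrate + coupling partner → target, the charged target merely sits there and adds to the amber reading:

violet share = (amber reading + charged target) / substrate = 85.2 %

Next I added a loss of target, taken as pseudo-first-order with constant κ. If the whole of λ were that loss, the charged target would shrink by exp(−λt):

violet share = (amber reading + charged target × exp(−λt)) / substrate = 37.1 %

The remaining processes, whatever slows the gain itself, would claim part of λ and put κ somewhere between zero and λ. I did not split it from these readings, so my own number was the midpoint, 61.1 %.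

The forecast gave orders of 1 in substrate and 0.6 in coupling partner, and 84 % for the violet flask, on the view of “a catalyst that switches on briefly”. Its violet share stood close to my first step and higher than my midpoint.

The violet flask gave 67.3 %, with orders 0.65 in substrate and 0.35 in coupling partner.

    substrate → intermediate (0.3672 /min)
    intermediate + coupling partner → target (1.104 /M/min)
    intermediate → side product (0.03366 /min)
    target + coupling partner → side product (0.4842 /M/min)
    2 coupling partner ⇌ idle reagent dimer, settled at all times (34.80 /M)

Target and coupling partner give side product with a constant of 0.484 /M/min. Taking the amber gain as unchanged, the violet flask held 38.6 mM above the amber reading at 23 min, against 60.0 mM charged, which reads as κ = 0.0192 /min, or 13.6 % of the amber λ. The green run reads λ = 0.117 /min, and with it a plateau reading of 119 mM. Run back from 16 min, that exponential curve reaches a quarter of the green substrate at 13.5 min, and the green run's own time was 13.3 min.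

Readings and results are simulated on assumed constants; noise was put on by code.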